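**Strategy**

Ring C is opened at C3–C4. Its C4 carbonyl sits on ring A ortho to the ether oxygen O1, C3 is an unsubstituted CH2 and C2 carries H, O1 and ring B, so ring C is the formal adduct of an ortho-formyl C–H bond across the C2=C3 bond of an aryl 1-arylvinyl ether. An enantioselective rhodium-catalysed intramolecular hydroacylation should therefore close ring C and create the only stereocentre, C2, in one operation. The precursor is achiral: a 2-(1-arylvinyloxy)benzaldehyde in which ring B already carries both prenyl groups, built by esterifying a salicylaldehyde with a 2,3-diprenylbenzoic acid and methylenating the aryl ester.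

Key step: step 10

Abbreviations: MOM = methoxymethyl; prenyl = 3-methylbut-2-en-1-yl.

Remark on the chemistry: which antipode of DTBM-SEGPHOS delivers hydride to the face of C2 that leads to 2S cannot be assigned with certainty by analogy; a model cyclisation settles the choice.

**Route**

Step 1
Reactants: 1 5-bromovanillin (3-bromo-4-hydroxy-5-methoxybenzaldehyde)
Product: 2 2,3-dibromo-4-hydroxy-5-methoxybenzaldehyde (5,6-dibromovanillin)
Conditions: Br2 (1.2 equiv), Fe powder (cat.), AcOH, 80 °C
Reagents that add atoms: bromine BrBr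
Why: Electrophilic aromatic bromination; the positions ortho and para to the phenol are blocked, so the methoxy group directs para and the second bromine should enter next to the first, ortho to the formyl group.

Step 2
Reactants: 2 2,3-dibromo-4-hydroxy-5-methoxybenzaldehyde
Product: 3 2,3-dibromo-4,5-dihydroxybenzaldehyde
Conditions: AlCl3 (1.2 equiv), pyridine (4.5 equiv), CH2Cl2, reflux; then 2 M HCl
Reagents that add atoms: none
Why: Lewis-acid-assisted SN2 O-demethylation (AlCl3 chelated by the ortho hydroxy/methoxy pair, pyridine as methyl acceptor), the standard opening of guaiacol-type aldehydes to catechols, which leaves the aryl bromides untouched.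

Step 3
Reactants: 3 2,3-dibromo-4,5-dihydroxybenzaldehyde
Product: 4 2,3-dibromo-4,5-bis(methoxymethoxy)benzaldehyde
Conditions: MOMCl (3 equiv), i-Pr2NEt (4 equiv), CH2Cl2, 0 °C to rt
Reagents that add atoms: chloromethyl methyl ether COCCl
Why: Williamson-type O-alkylation (MOM protection) of both catechol hydroxyls; the acetal ethers withstand the palladium, chlorite, titanium and rhodium steps and leave together at the end.

Step 4
Reactants: 4 2,3-dibromo-4,5-bis(methoxymethoxy)benzaldehyde
Product: 5 4,5-bis(methoxymethoxy)-2,3-bis(3-methylbut-2-en-1-yl)benzaldehyde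
Conditions: tributyl(prenyl)stannane (3 equiv), Pd(PPh3)4 (10 mol %), CuI (20 mol %), CsF (4 equiv), DMF, 80 °C
Reagents that add atoms: tributyl(3-methylbut-2-en-1-yl)stannane CC(C)=CC[Sn](CCCC)(CCCC)CCCC
Why: Twofold Stille cross-coupling; fluoride and the copper co-catalyst speed transmetalation at the hindered vicinal positions, reductive elimination at the unsubstituted allyl terminus should give the linear prenyl groups, and the aldehyde and MOM ethers are inert to the stannane.

Step 5
Reactants: 5 4,5-bis(methoxymethoxy)-2,3-bis(3-methylbut-2-en-1-yl)benzaldehyde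
Product: 6 4,5-bis(methoxymethoxy)-2,3-bis(3-methylbut-2-en-1-yl)benzoic acid
Conditions: NaClO2, NaH2PO4, 2-methyl-2-butene (large excess), t-BuOH/H2O, 0 °C to rt
Reagents that add atoms: sodium chlorite [Na+].[O-]Cl=O
Why: Pinnick oxidation of the aldehyde to the acid; the excess 2-methyl-2-butene takes up the hypochlorite so that the two prenyl groups should be spared, and the buffered medium leaves the MOM ethers intact.

Step 6
Reactants: 7 2,4,6-trihydroxybenzaldehyde
Product: 8 2-hydroxy-4,6-bis(methoxymethoxy)benzaldehyde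
Conditions: MOMCl (2.1 equiv), i-Pr2NEt (2.5 equiv), CH2Cl2, 0 °C to rt
Reagents that add atoms: chloromethyl methyl ether COCCl
Why: Selective Williamson-type MOM etherification; after two alkylations the remaining ortho hydroxyl is locked in the hydrogen bond to the formyl group, which leaves one free phenol for the ester.

Step 7
Reactants: 6 4,5-bis(methoxymethoxy)-2,3-bis(3-methylbut-2-en-1-yl)benzoic acid; 8 2-hydroxy-4,6-bis(methoxymethoxy)benzaldehyde
Product: 9 2-formyl-3,5-bis(methoxymethoxy)phenyl 4,5-bis(methoxymethoxy)-2,3-bis(3-methylbut-2-en-1-yl)benzoate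
Conditions: EDC·HCl (1.5 equiv), DMAP (0.3 equiv), CH2Cl2, rt
Reagents that add atoms: none
Why: Steglich esterification (carbodiimide activation, DMAP acyl transfer) joins the future O1 to the carboxyl carbon of ring B, the future C2.

Step 8
Reactants: 9 2-formyl-3,5-bis(methoxymethoxy)phenyl 4,5-bis(methoxymethoxy)-2,3-bis(3-methylbut-2-en-1-yl)benzoate
Product: 10 2-(dimethoxymethyl)-3,5-bis(methoxymethoxy)phenyl 4,5-bis(methoxymethoxy)-2,3-bis(3-methylbut-2-en-1-yl)benzoate
Conditions: HC(OMe)3 (5 equiv), MeOH, PPTS (cat.), rt; Et3N quench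
Reagents that add atoms: trimethyl orthoformate COC(OC)OC
Why: Acid-catalysed acetalisation with the orthoformate as dehydrating agent masks the aldehyde, which would otherwise be methylenated before the ester in step 9; PPTS at room temperature should leave the MOM ethers and prenyl groups alone.

Step 9
Reactants: 10 2-(dimethoxymethyl)-3,5-bis(methoxymethoxy)phenyl 4,5-bis(methoxymethoxy)-2,3-bis(3-methylbut-2-en-1-yl)benzoate
Product: 12 2-({1-[4,5-bis(methoxymethoxy)-2,3-bis(3-methylbut-2-en-1-yl)phenyl]ethenyl}oxy)-4,6-bis(methoxymethoxy)benzaldehyde, via acetal enol ether 11 (not isolated)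
Conditions: Cp2TiMe2 (3 equiv), toluene/THF, 70 °C, dark; then AcOH/NaOAc buffer (pH 5), THF/H2O, 0 °C
Reagents that add atoms: dimethyltitanocene [CH3-].[CH3-].c1cc[cH-]c1.c1cc[cH-]c1.[Ti+4]; water O
Why: Petasis methylenation (titanium methylidene, oxatitanacyclobutane, cycloreversion) turns the aryl ester C=O into the 1,1-disubstituted enol ether and so installs C3; the dimethyl acetal of a 2,4,6-trioxygenated benzaldehyde ionises far faster than the aryl enol ether or the MOM ethers are protonated, so the cold pH 5 buffer should unmask only the aldehyde.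

Step 10
Reactants: 12 2-({1-[4,5-bis(methoxymethoxy)-2,3-bis(3-methylbut-2-en-1-yl)phenyl]ethenyl}oxy)-4,6-bis(methoxymethoxy)benzaldehyde
Product: 13 (2S)-2-[4,5-bis(methoxymethoxy)-2,3-bis(3-methylbut-2-en-1-yl)phenyl]-5,7-bis(methoxymethoxy)-2,3-dihydro-4H-chromen-4-one
Conditions: [Rh(cod)Cl]2 (2.5 mol %), DTBM-SEGPHOS (5.5 mol %, antipode chosen for the 2S product), Na[B(3,5-(CF3)2C6H3)4] (5 mol %), anhydrous degassed 1,2-dichloroethane, 60 °C
Reagents that add atoms: none
Why: Proposed new method: oxidative addition of the cationic monovalent rhodium bisphosphine complex into the formyl C–H bond gives an acyl hydride of trivalent rhodium held by the ortho vinyl ether; the C2=C3 bond inserts into Rh–H with hydride going to the substituted carbon C2 and rhodium to the terminal CH2, and C–C reductive elimination from the seven-membered acyl–alkyl rhodacycle forms the C3–C4 bond. The closest known reaction type is the rhodium-catalysed enantioselective intramolecular hydroacylation of 2-(1-substituted vinyl)benzaldehydes to 3-substituted indanones and of ortho-(2-substituted allyl)benzaldehydes to 3-substituted tetralones; an aryl 1-arylvinyl ether has not served as the alkene. Ring C closes in the 6-endo-trig mode with respect to the enol ether. The C2 stereocentre is created by enantiofacial hydride delivery inside the chiral pocket of the DTBM-SEGPHOS–rhodium complex (catalyst control; the substrate has no stereocentre). The step needs endo rather than exo regiochemistry (exo would give a 2-aryl-2-methylbenzofuran-3-one), which the 1,1-disubstitution secures by disfavouring a tertiary alkyl–rhodium, and it needs insertion to outrun decarbonylation and β-aryloxy elimination, which chelation by the vinyl ether and the position of O1 inside the rhodacycle (no syn-coplanar Rh–C–C–O) should secure. The trisubstituted prenyl alkenes should not insert into Rh–H, and the MOM ethers are inert.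

Step 11
Reactants: 13 (2S)-2-[4,5-bis(methoxymethoxy)-2,3-bis(3-methylbut-2-en-1-yl)phenyl]-5,7-bis(methoxymethoxy)-2,3-dihydro-4H-chromen-4-one
Product: 14 (2S)-2-[4,5-dihydroxy-2,3-bis(3-methylbut-2-en-1-yl)phenyl]-5,7-dihydroxy-2,3-dihydro-4H-chromen-4-one
Conditions: HCl (3 M aq.), MeOH/THF, 40 °C
Reagents that add atoms: none
Why: Acid-catalysed acetal exchange (MOM cleavage) frees the four phenols; under acid the base-mediated retro-oxa-Michael opening is not available, so C2 should keep its configuration, and at 40 °C addition of the 4′-hydroxyl to the neighbouring prenyl group should stay slow.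

**Compound list**

1 | 5-bromovanillin (3-bromo-4-hydroxy-5-methoxybenzaldehyde) | O=Cc1cc(Br)c(O)c(OC)c1 | starting material
2 | 2,3-dibromo-4-hydroxy-5-methoxybenzaldehyde | O=Cc1cc(OC)c(O)c(Br)c1Br | intermediate
3 | 2,3-dibromo-4,5-dihydroxybenzaldehyde | O=Cc1cc(O)c(O)c(Br)c1Br | intermediate
4 | 2,3-dibromo-4,5-bis(methoxymethoxy)benzaldehyde | O=Cc1cc(OCOC)c(OCOC)c(Br)c1Br | intermediate
5 | 4,5-bis(methoxymethoxy)-2,3-bis(3-methylbut-2-en-1-yl)benzaldehyde | O=Cc1cc(OCOC)c(OCOC)c(CC=C(C)C)c1CC=C(C)C | intermediate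
6 | 4,5-bis(methoxymethoxy)-2,3-bis(3-methylbut-2-en-1-yl)benzoic acid | OC(=O)c1cc(OCOC)c(OCOC)c(CC=C(C)C)c1CC=C(C)C | intermediate
7 | 2,4,6-trihydroxybenzaldehyde | O=Cc1c(O)cc(O)cc1O | starting material
8 | 2-hydroxy-4,6-bis(methoxymethoxy)benzaldehyde | O=Cc1c(O)cc(OCOC)cc1OCOC | intermediate
9 | 2-formyl-3,5-bis(methoxymethoxy)phenyl 4,5-bis(methoxymethoxy)-2,3-bis(3-methylbut-2-en-1-yl)benzoate | O=Cc1c(OC(=O)c2cc(OCOC)c(OCOC)c(CC=C(C)C)c2CC=C(C)C)cc(OCOC)cc1OCOC | intermediate
10 | 2-(dimethoxymethyl)-3,5-bis(methoxymethoxy)phenyl 4,5-bis(methoxymethoxy)-2,3-bis(3-methylbut-2-en-1-yl)benzoate | COC(OC)c1c(OC(=O)c2cc(OCOC)c(OCOC)c(CC=C(C)C)c2CC=C(C)C)cc(OCOC)cc1OCOC | intermediate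
11 | 1-{1-[2-(dimethoxymethyl)-3,5-bis(methoxymethoxy)phenoxy]ethenyl}-4,5-bis(methoxymethoxy)-2,3-bis(3-methylbut-2-en-1-yl)benzene (acetal enol ether, not isolated) | COC(OC)c1c(OC(=C)c2cc(OCOC)c(OCOC)c(CC=C(C)C)c2CC=C(C)C)cc(OCOC)cc1OCOC | intermediate
12 | 2-({1-[4,5-bis(methoxymethoxy)-2,3-bis(3-methylbut-2-en-1-yl)phenyl]ethenyl}oxy)-4,6-bis(methoxymethoxy)benzaldehyde | O=Cc1c(OC(=C)c2cc(OCOC)c(OCOC)c(CC=C(C)C)c2CC=C(C)C)cc(OCOC)cc1OCOC | intermediate
13 | (2S)-2-[4,5-bis(methoxymethoxy)-2,3-bis(3-methylbut-2-en-1-yl)phenyl]-5,7-bis(methoxymethoxy)-2,3-dihydro-4H-chromen-4-one | CC(C)=CCc1c([C@@H]2CC(=O)c3c(OCOC)cc(OCOC)cc3O2)cc(OCOC)c(OCOC)c1CC=C(C)C | intermediate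
14 | (2S)-2-[4,5-dihydroxy-2,3-bis(3-methylbut-2-en-1-yl)phenyl]-5,7-dihydroxy-2,3-dihydro-4H-chromen-4-one | CC(C)=CCc1c([C@@H]2CC(=O)c3c(O)cc(O)cc3O2)cc(O)c(O)c1CC=C(C)C | target

**Step count and risks**

Total steps: 11. Longest linear sequence: 10 (steps 1–5 and 7–11).

Steps most likely to fail:

1. Step 10 (proposed new method). What may go wrong: decarbonylation of the acyl rhodium hydride of the doubly ortho-substituted aldehyde; Lewis-acid-triggered Prins-type attack of the enol ether on the formyl group; weak enantiofacial discrimination because the ortho-prenyl ring B is twisted out of the enol ether plane. Fallback by known chemistry, setting out from 8 and 5 and coming back at 14: Roskamp homologation of 8 (tert-butyl diazoacetate, SnCl2 cat., CH2Cl2) would give the β-keto ester tert-butyl 3-[2-hydroxy-4,6-bis(methoxymethoxy)phenyl]-3-oxopropanoate F1. Knoevenagel condensation of this with 5 (piperidine, AcOH, toluene, molecular sieves) would give the alkylidene β-keto ester tert-butyl 2-[2-hydroxy-4,6-bis(methoxymethoxy)benzoyl]-3-[4,5-bis(methoxymethoxy)-2,3-bis(3-methylbut-2-en-1-yl)phenyl]prop-2-enoate F2. Enantioselective 6-endo oxa-Michael cyclisation under a bifunctional cinchona-alkaloid thiourea (the quinine- or quinidine-derived pseudo-enantiomer that leads to 2S; toluene, −25 °C) would give tert-butyl (2S)-2-[4,5-bis(methoxymethoxy)-2,3-bis(3-methylbut-2-en-1-yl)phenyl]-5,7-bis(methoxymethoxy)-4-oxo-3,4-dihydro-2H-chromene-3-carboxylate F3. TsOH·H2O in toluene/MeOH at 60 °C would then remove the tert-butyl ester with decarboxylation together with the four MOM groups, arriving at 14 without step 11.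

2. Step 9. What may go wrong: slow methylenation of the hindered, doubly ortho-flanked aryl ester; protonation and hydrolysis of the enol ether during the acidic unmasking; the acetalisation of step 8 could also suffer neighbouring-group-assisted methanolysis of the aryl ester. Fallback with an acid-free mask at the alcohol level, setting out from 9 and coming back at 12: hydrosilylation of the aldehyde (Et3SiH, RhCl(PPh3)3 cat., toluene, 60 °C; no free alkoxide, hence no acyl migration) would give 2-{[(triethylsilyl)oxy]methyl}-3,5-bis(methoxymethoxy)phenyl 4,5-bis(methoxymethoxy)-2,3-bis(3-methylbut-2-en-1-yl)benzoate F4. Petasis methylenation (Cp2TiMe2, toluene, 70 °C) would give triethyl{[2-({1-[4,5-bis(methoxymethoxy)-2,3-bis(3-methylbut-2-en-1-yl)phenyl]ethenyl}oxy)-4,6-bis(methoxymethoxy)phenyl]methoxy}silane F5. TBAF in THF at 0 °C would give [2-({1-[4,5-bis(methoxymethoxy)-2,3-bis(3-methylbut-2-en-1-yl)phenyl]ethenyl}oxy)-4,6-bis(methoxymethoxy)phenyl]methanol F6, and activated MnO2 in CH2Cl2 would oxidise this benzylic alcohol to 12.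

3. Step 4. What may go wrong: stalling after the first coupling at the hindered vicinal bromide, protodebromination, allyl transfer to the formyl group, or γ-attack giving reverse-prenyl isomers. Fallback at the ester oxidation level with an allylzinc nucleophile, setting out from 4 and coming back at 6: oxidative esterification (I2, KOH, MeOH, 0 °C) would give methyl 2,3-dibromo-4,5-bis(methoxymethoxy)benzoate F7. Twofold linear-selective Negishi coupling (prenylzinc bromide, Pd(OAc)2 with a bulky dialkylbiarylphosphine such as SPhos, THF, rt) would give methyl 4,5-bis(methoxymethoxy)-2,3-bis(3-methylbut-2-en-1-yl)benzoate F8. Saponification (LiOH, THF/H2O; then dilute HCl) would give 6.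

Further compounds
F1 | step 10 | tert-butyl 3-[2-hydroxy-4,6-bis(methoxymethoxy)phenyl]-3-oxopropanoate | CC(C)(C)OC(=O)CC(=O)c1c(O)cc(OCOC)cc1OCOC
F2 | step 10 | tert-butyl 2-[2-hydroxy-4,6-bis(methoxymethoxy)benzoyl]-3-[4,5-bis(methoxymethoxy)-2,3-bis(3-methylbut-2-en-1-yl)phenyl]prop-2-enoate | CC(C)(C)OC(=O)C(=Cc1cc(OCOC)c(OCOC)c(CC=C(C)C)c1CC=C(C)C)C(=O)c1c(O)cc(OCOC)cc1OCOC
F3 | step 10 | tert-butyl (2S)-2-[4,5-bis(methoxymethoxy)-2,3-bis(3-methylbut-2-en-1-yl)phenyl]-5,7-bis(methoxymethoxy)-4-oxo-3,4-dihydro-2H-chromene-3-carboxylate | CC(C)=CCc1c([C@@H]2C(C(=O)OC(C)(C)C)C(=O)c3c(OCOC)cc(OCOC)cc3O2)cc(OCOC)c(OCOC)c1CC=C(C)C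
F4 | step 9 | 2-{[(triethylsilyl)oxy]methyl}-3,5-bis(methoxymethoxy)phenyl 4,5-bis(methoxymethoxy)-2,3-bis(3-methylbut-2-en-1-yl)benzoate | CC[Si](CC)(CC)OCc1c(OC(=O)c2cc(OCOC)c(OCOC)c(CC=C(C)C)c2CC=C(C)C)cc(OCOC)cc1OCOC
F5 | step 9 | triethyl{[2-({1-[4,5-bis(methoxymethoxy)-2,3-bis(3-methylbut-2-en-1-yl)phenyl]ethenyl}oxy)-4,6-bis(methoxymethoxy)phenyl]methoxy}silane | CC[Si](CC)(CC)OCc1c(OC(=C)c2cc(OCOC)c(OCOC)c(CC=C(C)C)c2CC=C(C)C)cc(OCOC)cc1OCOC
F6 | step 9 | [2-({1-[4,5-bis(methoxymethoxy)-2,3-bis(3-methylbut-2-en-1-yl)phenyl]ethenyl}oxy)-4,6-bis(methoxymethoxy)phenyl]methanol | OCc1c(OC(=C)c2cc(OCOC)c(OCOC)c(CC=C(C)C)c2CC=C(C)C)cc(OCOC)cc1OCOC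
F7 | step 4 | methyl 2,3-dibromo-4,5-bis(methoxymethoxy)benzoate | COC(=O)c1cc(OCOC)c(OCOC)c(Br)c1Br
F8 | step 4 | methyl 4,5-bis(methoxymethoxy)-2,3-bis(3-methylbut-2-en-1-yl)benzoate | COC(=O)c1cc(OCOC)c(OCOC)c(CC=C(C)C)c1CC=C(C)C
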